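The numbers are those of an exercise; what happens was integrated by code.

At late times step 4 has run one way for far longer than its half-life, so expect substrate, intermediate B and intermediate D to have drained into intermediate A, intermediate C and product.

| setting | alpha | beta | epsilon | theta |
|---|---|---|---|---|
| substrate | 0.050 M (fed, over 4.80 d) | 0.050 M | 0.050 M | 0.050 M |
| reagent | 0.0450 M | 0.0450 M | 0.0450 M | 0.0450 M (fed, over 4.80 d) |
| time | 6.0 d | 6.0 d |  | 6.0 d |
| remark | all but substrate at the start; substrate goes in evenly over 4.80 d, the run ends at 6.0 d | a closed flask charged with all of it at once and left for 6.0 d | a single well-mixed tank run continuously and read at steady state, 6.0 d in it on average | a stirred flask in which reagent is dosed at a steady rate over 4.80 d without added volume, worked up at 6.0 d |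

    intermediate B ⇌ intermediate D (K1 = 0.778, k1 = 0.00202 min⁻¹)
    reagent + intermediate C ⇌ product (K2 = 14 L mol⁻¹, k2 = 0.0124 L mol⁻¹ min⁻¹)
    substrate + reagent ⇌ intermediate B (K3 = 10 L mol⁻¹, k3 = 0.0229 L mol⁻¹ min⁻¹)
    substrate → intermediate A (k4 = 0.00170 min⁻¹)
    reagent + intermediate A ⇌ intermediate C (K5 = 149 L mol⁻¹, k5 = 0.0318 L mol⁻¹ min⁻¹)

* the set-up with the highest amount of product at the outlet or at the end, in percent of the substrate put in ("none" if the first two lie within 2 percentage points) (alpha / beta / epsilon / theta / none)
* amount of product at the outlet or at the end, in percent of the substrate put in, alpha
* amount of product at the outlet or at the end, in percent of the substrate put in, beta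
* amount of product at the outlet or at the end, in percent of the substrate put in, epsilon
* amount of product at the outlet or at the end, in percent of the substrate put in, theta

- the stated concentrations are those of everything mixed, before any reaction; amounts are the same in each set-up
- the feed brings no volume worth counting
- run time (alpha): 6.0 d

1. Let r be the free reagent at the end, a the ratio of intermediate C to intermediate A (r times the constant of step 5), and b the ratio of product to intermediate A (a times r times the constant of step 2). Product carries two reagent units, and intermediate C carries one. The balance therefore returns r as the reagent charge minus the substrate charge times (a+2b)/(1+a+b).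

2. Upper bound: try r = 0.0112 M. The balance returns 0.00752 M, which is less, so this r is too high and the end-state product share b/(1+a+b) lies below 8.98%.

3. Lower bound: try r = 0.00900 M. The balance returns 0.0116 M, which is more, so the end-state share lies above 6.73%.

4. Tightening: a straight line between the two misses gives r = 0.00991 M. The end concentration of product, its level under thermodynamic control, is then 0.00382 M.

5. Product's way back has a half-life of 0.543 d, far shorter than the run, so I commit beta to 7.64%. Alpha has 1.20 d after its feed ends, about twice that half-life, so I expect it to lie off that value.

6. The forecast gives alpha 9.2%, beta 8.3%, epsilon 7.7%, theta 6.8% and best none, saying “Keeping reagent in excess by feeding substrate gives a small overshoot and dosing reagent late undershoots”. Its alpha stands above my bracket, and its beta inside.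

7. The simulation gives alpha 8.03%, beta 7.64%, epsilon 7.70%, theta 7.74% and best none, with alpha and beta 0.39 percentage points apart.

In alpha, product stands 0.38 points above the end value at 6.00 d and reads 7.61% at 60.0 d, so it is still coming down. Now take beta with substrate at 0.020 M. Trials of r at 0.0225 M and 0.0270 M return 0.0248 M and 0.0234 M. The straight line gives 0.0243 M, and the product share comes to 21.0%. That neighbouring flask holds 20.9% product at 6.00 d.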